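The route rests on cutting ring B at two neighbouring atoms at once: the CH2–C1' bond to ring A and the C2'–Br bond. A methylene at C1' and a bromine at C2', lying beside the C3' bromine, are the footprint of a carbon nucleophile and a bromine electrophile added across the C1'≡C2' bond of 3-bromo-4,5-dimethoxybenzyne. In one flask the aryne is released from an ortho-iodoaryl 4-chlorobenzenesulfonate. It is carbomagnesiated at C1' by the ring A benzylic Grignard reagent, which already carries its bromine, both methoxy groups and a silyl-protected hydroxyethyl arm. The C2' arylmagnesium is then brominated. Desilylation, demethylation and sulfation of the primary alcohol complete the synthesis.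

Key step: step 11

Numbering: ring A has C1 hydroxyethyl arm, C2 CH2 bridge, C3 Br, C4 and C5 oxygen, C6 H. Ring B has C1' CH2 bridge, C2' and C3' Br, C4' and C5' oxygen, C6' H.
Remark: the target has no stereocentre and is taken in the protonated hydrogen sulfate form drawn, reached from its salt by cation exchange; 1 and 11 are catalogue compounds.

Step 1
Reactants: 1 3-bromo-4,5-dimethoxybenzaldehyde
Product: 2 1-bromo-5-ethenyl-2,3-dimethoxybenzene
Conditions: Ph3PCH3Br, KOtBu, THF, 0 °C → rt
Reagents that add atoms: methyltriphenylphosphonium bromide, C[P+](c1ccccc1)(c1ccccc1)c1ccccc1.[Br-]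
Why: Wittig methylenation of an unhindered, non-enolisable aromatic aldehyde is dependable, and this starting material fixes the ring A bromine beside the two methoxy groups with no regiochemical question.

Step 2
Reactants: 2 1-bromo-5-ethenyl-2,3-dimethoxybenzene
Product: 4 2-(3-bromo-4,5-dimethoxyphenyl)ethanol, via B-alkyl-9-BBN adduct 3 (not isolated)
Conditions: 9-BBN, THF, 0 °C → rt; then NaOH, H2O2, 0 °C → rt
Reagents that add atoms: hydrogen peroxide, OO
Why: In this hydroboration–oxidation the bulky 9-BBN places boron on the terminal styrene carbon (anti-Markovnikov), and alkaline peroxide exchanges boron for hydroxyl without touching the aryl bromide.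

Step 3
Reactants: 4 2-(3-bromo-4,5-dimethoxyphenyl)ethanol
Product: 5 tert-butyl[2-(3-bromo-4,5-dimethoxyphenyl)ethoxy]diphenylsilane
Conditions: TBDPSCl, imidazole, DMF, rt
Reagents that add atoms: tert-butyl(chloro)diphenylsilane, CC(C)(C)[Si](Cl)(c1ccccc1)c1ccccc1
Why: This is a standard imidazole-promoted silylation, and the acid-robust, bulky tert-butyldiphenylsilyl group is chosen because it must outlast the Lewis acid of step 4 and keep the ether oxygen from closing onto the benzylic chloride of 9 to form an isochroman.

Step 4
Reactants: 5 tert-butyl[2-(3-bromo-4,5-dimethoxyphenyl)ethoxy]diphenylsilane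
Product: 6 2-bromo-6-[2-(tert-butyldiphenylsilyloxy)ethyl]-3,4-dimethoxybenzaldehyde
Conditions: Cl2CHOMe, TiCl4, CH2Cl2, −78 → 0 °C; then H2O
Reagents that add atoms: dichloromethyl methyl ether, COC(Cl)Cl; water, O
Why: Rieche formylation (Friedel–Crafts type) should go to C2 of ring A, para to the in-plane C5 methoxy group, as halogen and benzyl electrophiles do in 3-bromo-4,5-dimethoxyphenyl systems, whereas C6 is only ortho-activated and is screened by the methyl of that same methoxy group.

Step 5
Reactants: 6 2-bromo-6-[2-(tert-butyldiphenylsilyloxy)ethyl]-3,4-dimethoxybenzaldehyde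
Product: 7 {2-bromo-6-[2-(tert-butyldiphenylsilyloxy)ethyl]-3,4-dimethoxyphenyl}methanol
Conditions: NaBH4, THF–MeOH, 0 °C
Reagents that add atoms: none
Why: Borohydride reduction of an aldehyde is chemoselective and leaves the aryl bromide and the silyl ether alone.

Step 6
Reactants: 7 {2-bromo-6-[2-(tert-butyldiphenylsilyloxy)ethyl]-3,4-dimethoxyphenyl}methanol
Product: 9 tert-butyl{2-[3-bromo-2-(chloromethyl)-4,5-dimethoxyphenyl]ethoxy}diphenylsilane, via benzylic mesylate 8 (not isolated)
Conditions: MsCl, Et3N, CH2Cl2, 0 °C; then LiCl, THF, rt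
Reagents that add atoms: lithium chloride, [Li+].[Cl-]
Why: Mesylation followed by SN2 displacement with chloride runs under amine-buffered conditions, so no acid is present to ionise the electron-rich benzylic position or loosen the silyl ether.

Step 7
Reactants: 9 tert-butyl{2-[3-bromo-2-(chloromethyl)-4,5-dimethoxyphenyl]ethoxy}diphenylsilane
Product: 10 {2-bromo-6-[2-(tert-butyldiphenylsilyloxy)ethyl]-3,4-dimethoxybenzyl}magnesium chloride (titrated stock solution)
Conditions: Mg turnings (excess, activated with 1,2-dibromoethane), 2-MeTHF, 0 °C, slow addition of dilute 9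
Reagents that add atoms: magnesium, [Mg]
Why: In this Grignard formation magnesium inserts into a benzylic carbon–chlorine bond much faster than into an electron-rich aryl bromide (2-bromobenzyl Grignard reagents are standard reagents), and slow addition at high dilution to excess metal in 2-MeTHF holds back Wurtz coupling.

Step 8
Reactants: 11 2-bromo-3,4-dimethoxybenzaldehyde
Product: 13 2-bromo-3,4-dimethoxyphenol, via aryl formate 12 (not isolated)
Conditions: mCPBA, CH2Cl2, 0 °C → rt; then MeOH, HCl (cat.), rt
Reagents that add atoms: 3-chloroperoxybenzoic acid, O=C(OO)c1cccc(Cl)c1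
Why: In the Baeyer–Villiger oxidation the electron-rich aryl group with its para methoxy substituent migrates in preference to hydride, the formate is methanolysed in the same flask, and the future C3' bromine thus sits beside the phenol from the outset.

Step 9
Reactants: 13 2-bromo-3,4-dimethoxyphenol
Product: 14 2-bromo-6-iodo-3,4-dimethoxyphenol
Conditions: NIS, MeCN, 0 °C, dark
Reagents that add atoms: N-iodosuccinimide, O=C1CCC(=O)N1I
Why: Electrophilic aromatic iodination is steered to C6 by the ortho hydroxyl and the para C3 methoxy group together, the only other free position being meta to the hydroxyl, and introducing iodine last excludes halogen scrambling.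

Step 10
Reactants: 14 2-bromo-6-iodo-3,4-dimethoxyphenol
Product: 15 2-bromo-6-iodo-3,4-dimethoxyphenyl 4-chlorobenzenesulfonate
Conditions: 4-ClC6H4SO2Cl, Et3N, DMAP (cat.), CH2Cl2, 0 °C → rt
Reagents that add atoms: 4-chlorobenzenesulfonyl chloride, O=S(=O)(Cl)c1ccc(Cl)cc1
Why: O-Sulfonylation of an acidic 2,6-dihalophenol proceeds readily with amine base and nucleophilic catalysis, and this arenesulfonate stays put at −78 °C beside a metalated carbon yet departs on gentle warming.

Step 11
Reactants: 15 2-bromo-6-iodo-3,4-dimethoxyphenyl 4-chlorobenzenesulfonate; 10 {2-bromo-6-[2-(tert-butyldiphenylsilyloxy)ethyl]-3,4-dimethoxybenzyl}magnesium chloride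
Product: 19 tert-butyl{2-[3-bromo-2-(2,3-dibromo-4,5-dimethoxybenzyl)-4,5-dimethoxyphenyl]ethoxy}diphenylsilane, via magnesiated sulfonate 16 (not isolated), via 3-bromo-4,5-dimethoxybenzyne 17 (not isolated), via C2'-arylmagnesium chloride 18 (not isolated)
Conditions: 15, iPrMgCl (1.0 equiv), THF, −78 °C; then 10 (1.5 equiv), −78 → −20 °C; then (BrCl2C)2, −40 → 0 °C
Reagents that add atoms: 1,2-dibromo-1,1,2,2-tetrachloroethane, ClC(Cl)(Br)C(Cl)(Cl)Br
Why: Iodine–magnesium exchange on 15 at −78 °C is far faster than any attack on its aryl bromide or sulfonate and gives 16, which persists at that temperature, so all iPrMgCl is spent before 10 is added and aryne 17, formed by loss of the sulfonate on warming, meets only the benzylic nucleophile. Carbomagnesiation of the strained triple bond forms the CH2–C1' bond and leaves magnesium on C2' (18), and halogen transfer from (BrCl2C)2 then forms the C2'–Br bond; the closest known reaction type is the addition of Grignard reagents to arynes released from 2-iodoaryl sulfonates with an electrophilic quench of the resulting arylmagnesium. No ring is closed and no stereocentre is created. The regioselectivity needed is attack at C1': the electron-withdrawing C3' bromine distorts the aryne so that C1' is the more linear and more electrophilic terminus, the developing carbanion sits next to bromine where it is best stabilised, and the bulky nucleophile avoids the flanked C2'. Both ortho positions of 10 are blocked, so it can react only through its CH2 carbon. The chemoselectivity needed is bromination of 18 before it loses MgBrCl to give a second aryne, and this is secured because the arenesulfonate is a much better leaving group than bromide, so that 17 forms and is consumed below the temperature at which an ortho-bromoarylmagnesium eliminates.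

Step 12
Reactants: 19 tert-butyl{2-[3-bromo-2-(2,3-dibromo-4,5-dimethoxybenzyl)-4,5-dimethoxyphenyl]ethoxy}diphenylsilane
Product: 20 2-[3-bromo-2-(2,3-dibromo-4,5-dimethoxybenzyl)-4,5-dimethoxyphenyl]ethanol
Conditions: TBAF, THF, rt
Reagents that add atoms: none
Why: Fluoride-mediated desilylation, driven by the strong silicon–fluorine bond, touches neither aryl bromides nor methyl ethers, and it precedes the demethylation because BBr3 can turn alkyl silyl ethers directly into alkyl bromides.

Step 13
Reactants: 20 2-[3-bromo-2-(2,3-dibromo-4,5-dimethoxybenzyl)-4,5-dimethoxyphenyl]ethanol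
Product: 21 3-bromo-4-(2,3-dibromo-4,5-dihydroxybenzyl)-5-(2-hydroxyethyl)benzene-1,2-diol
Conditions: BBr3 (excess), CH2Cl2, −78 → 0 °C; then H2O
Reagents that add atoms: none
Why: Lewis-acid ether cleavage with BBr3 is the standard demethylation of brominated catechol dimethyl ethers and spares aryl bromides and the diarylmethane, while the primary alcohol is only held as a borate ester that hydrolysis returns, provided the mixture stays at or below 0 °C so that bromide does not displace it.

Step 14
Reactants: 21 3-bromo-4-(2,3-dibromo-4,5-dihydroxybenzyl)-5-(2-hydroxyethyl)benzene-1,2-diol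
Product: 22 2-[3-bromo-2-(2,3-dibromo-4,5-dihydroxybenzyl)-4,5-dihydroxyphenyl]ethyl hydrogen sulfate
Conditions: SO3·pyridine (1.1 equiv), DMF, 0 °C, argon; then cation-exchange resin (H+ form), reversed-phase chromatography
Reagents that add atoms: sulfur trioxide–pyridine complex, O=S(=O)([O-])[n+]1ccccc1
Why: In O-sulfation with an SO3–amine complex and no base able to form phenoxides, the unhindered primary alcohol is the best nucleophile, the four phenols being hydrogen-bonded catechol hydroxyls on bromine-bearing rings, so about one equivalent at low temperature should go to the side chain.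

Compound list
1 | 3-bromo-4,5-dimethoxybenzaldehyde | COc1cc(C=O)cc(Br)c1OC | starting material
2 | 1-bromo-5-ethenyl-2,3-dimethoxybenzene | COc1cc(C=C)cc(Br)c1OC | intermediate
3 | 9-[2-(3-bromo-4,5-dimethoxyphenyl)ethyl]-9-borabicyclo[3.3.1]nonane | COc1cc(CCB2C3CCCC2CCC3)cc(Br)c1OC | intermediate
4 | 2-(3-bromo-4,5-dimethoxyphenyl)ethanol | COc1cc(CCO)cc(Br)c1OC | intermediate
5 | tert-butyl[2-(3-bromo-4,5-dimethoxyphenyl)ethoxy]diphenylsilane | COc1cc(CCO[Si](c2ccccc2)(c2ccccc2)C(C)(C)C)cc(Br)c1OC | intermediate
6 | 2-bromo-6-[2-(tert-butyldiphenylsilyloxy)ethyl]-3,4-dimethoxybenzaldehyde | COc1cc(CCO[Si](c2ccccc2)(c2ccccc2)C(C)(C)C)c(C=O)c(Br)c1OC | intermediate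
7 | {2-bromo-6-[2-(tert-butyldiphenylsilyloxy)ethyl]-3,4-dimethoxyphenyl}methanol | COc1cc(CCO[Si](c2ccccc2)(c2ccccc2)C(C)(C)C)c(CO)c(Br)c1OC | intermediate
8 | 2-bromo-6-[2-(tert-butyldiphenylsilyloxy)ethyl]-3,4-dimethoxybenzyl methanesulfonate | COc1cc(CCO[Si](c2ccccc2)(c2ccccc2)C(C)(C)C)c(COS(C)(=O)=O)c(Br)c1OC | intermediate
9 | tert-butyl{2-[3-bromo-2-(chloromethyl)-4,5-dimethoxyphenyl]ethoxy}diphenylsilane | COc1cc(CCO[Si](c2ccccc2)(c2ccccc2)C(C)(C)C)c(CCl)c(Br)c1OC | intermediate
10 | {2-bromo-6-[2-(tert-butyldiphenylsilyloxy)ethyl]-3,4-dimethoxybenzyl}magnesium chloride | COc1cc(CCO[Si](c2ccccc2)(c2ccccc2)C(C)(C)C)c(C[Mg]Cl)c(Br)c1OC | intermediate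
11 | 2-bromo-3,4-dimethoxybenzaldehyde | COc1ccc(C=O)c(Br)c1OC | starting material
12 | 2-bromo-3,4-dimethoxyphenyl formate | COc1ccc(OC=O)c(Br)c1OC | intermediate
13 | 2-bromo-3,4-dimethoxyphenol | COc1ccc(O)c(Br)c1OC | intermediate
14 | 2-bromo-6-iodo-3,4-dimethoxyphenol | COc1cc(I)c(O)c(Br)c1OC | intermediate
15 | 2-bromo-6-iodo-3,4-dimethoxyphenyl 4-chlorobenzenesulfonate | COc1cc(I)c(OS(=O)(=O)c2ccc(Cl)cc2)c(Br)c1OC | intermediate
16 | [3-bromo-2-(4-chlorophenylsulfonyloxy)-4,5-dimethoxyphenyl]magnesium chloride | COc1cc([Mg]Cl)c(OS(=O)(=O)c2ccc(Cl)cc2)c(Br)c1OC | intermediate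
17 | 3-bromo-4,5-dimethoxybenzyne | COC1=CC#CC(Br)=C1OC | intermediate
18 | (2-bromo-6-{2-bromo-6-[2-(tert-butyldiphenylsilyloxy)ethyl]-3,4-dimethoxybenzyl}-3,4-dimethoxyphenyl)magnesium chloride | COc1cc(CCO[Si](c2ccccc2)(c2ccccc2)C(C)(C)C)c(Cc2cc(OC)c(OC)c(Br)c2[Mg]Cl)c(Br)c1OC | intermediate
19 | tert-butyl{2-[3-bromo-2-(2,3-dibromo-4,5-dimethoxybenzyl)-4,5-dimethoxyphenyl]ethoxy}diphenylsilane | COc1cc(CCO[Si](c2ccccc2)(c2ccccc2)C(C)(C)C)c(Cc2cc(OC)c(OC)c(Br)c2Br)c(Br)c1OC | intermediate
20 | 2-[3-bromo-2-(2,3-dibromo-4,5-dimethoxybenzyl)-4,5-dimethoxyphenyl]ethanol | COc1cc(CCO)c(Cc2cc(OC)c(OC)c(Br)c2Br)c(Br)c1OC | intermediate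
21 | 3-bromo-4-(2,3-dibromo-4,5-dihydroxybenzyl)-5-(2-hydroxyethyl)benzene-1,2-diol | OCCc1cc(O)c(O)c(Br)c1Cc1cc(O)c(O)c(Br)c1Br | intermediate
22 | 2-[3-bromo-2-(2,3-dibromo-4,5-dihydroxybenzyl)-4,5-dihydroxyphenyl]ethyl hydrogen sulfate | O=S(=O)(O)OCCc1cc(O)c(O)c(Br)c1Cc1cc(O)c(O)c(Br)c1Br | target

Total step count: 14. Longest linear sequence: 11 steps (steps 1–7, then 11–14).

Steps most likely to fail

Step 11. The nucleophile may add at the wrong aryne terminus. The new ortho-bromoarylmagnesium may eliminate early and take up a second equivalent of nucleophile. The Grignard reagent may also attack at sulfur instead of waiting for the aryne. Fallback, from 1 and 5 back to 19: the diarylmethane is made by Friedel–Crafts benzylation. Aldehyde 1 is brominated para to its C5 methoxy group (Br2, Fe powder, AcOH) to give 2,3-dibromo-4,5-dimethoxybenzaldehyde F1. NaBH4 reduces this to (2,3-dibromo-4,5-dimethoxyphenyl)methanol F2. F2 is ionised with catalytic FeCl3 in CH2Cl2 in the presence of silyl ether 5, which is attacked at C2 of ring A for the same reasons as in step 4, and the route is rejoined at 19.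

Step 7. Wurtz homocoupling of the electron-rich benzylic chloride may occur on the metal surface. Initiation may be sluggish, or magnesium may insert competitively into the aryl carbon–bromine bond. Fallback, from 9 back to 10: the benzylic magnesium reagent is released by sulfur–magnesium exchange in homogeneous solution, where no benzylic halide is left to couple. Chloride 9 alkylates 2'-iodobiphenyl-2-thiol (K2CO3, DMF) to give the benzyl 2'-iodobiphenyl-2-yl sulfide F3. iPrMgCl at −50 °C exchanges only the iodine and gives the biarylmagnesium chloride F4. Addition of tBuOLi at −20 °C makes the aryl carbanion close onto sulfur, so that dibenzothiophene is expelled and the benzylic magnesium reagent 10 is set free.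

Step 14. Sulfation may occur at phenolic oxygen, multiple sulfation may take place, and the catechols may oxidise in air during isolation of the very polar product. Fallback, from 21 back to 22: kinetic chemoselectivity is replaced by temporary masking. Pentaol 21 is condensed with two equivalents of phenylboronic acid (toluene, azeotropic removal of water). This ties each catechol into a five-membered cyclic boronate and gives the bis(phenylboronate) alcohol F5. SO3·pyridine then sulfates the only remaining hydroxyl to give the sulfated bis(phenylboronate) F6. Aqueous work-up hydrolyses both boronates and delivers 22.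

Further compounds
F1 | step 11 | 2,3-dibromo-4,5-dimethoxybenzaldehyde | COc1cc(C=O)c(Br)c(Br)c1OC
F2 | step 11 | (2,3-dibromo-4,5-dimethoxyphenyl)methanol | COc1cc(CO)c(Br)c(Br)c1OC
F3 | step 7 | benzyl 2'-iodobiphenyl-2-yl sulfide of ring A (2-bromo-6-[2-(tert-butyldiphenylsilyloxy)ethyl]-3,4-dimethoxybenzyl 2'-iodobiphenyl-2-yl sulfide) | COc1cc(CCO[Si](c2ccccc2)(c2ccccc2)C(C)(C)C)c(CSc2ccccc2-c2ccccc2I)c(Br)c1OC
F4 | step 7 | biarylmagnesium chloride from F3 | COc1cc(CCO[Si](c2ccccc2)(c2ccccc2)C(C)(C)C)c(CSc2ccccc2-c2ccccc2[Mg]Cl)c(Br)c1OC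
F5 | step 14 | bis(phenylboronate) alcohol of 21 | OCCc1cc2OB(c3ccccc3)Oc2c(Br)c1Cc1cc2OB(c3ccccc3)Oc2c(Br)c1Br
F6 | step 14 | sulfated bis(phenylboronate) | O=S(=O)(O)OCCc1cc2OB(c3ccccc3)Oc2c(Br)c1Cc1cc2OB(c3ccccc3)Oc2c(Br)c1Br
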